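## Retrosynthetic overview

1. Target 18 ⇐ diol 17 by regioselective methylation of the equatorial C3–OH of the cis-2,3-diol ⇐ acetonide 16.
2. 16 ⇐ anodic dehydrogenative (3+2) annulation of silyl enol ether 13 with (E)-isoelemicin 14, forming C5–C6 then C1–C7 and closing the cyclopentanone onto the existing six-membered ring.
3. 13 ⇐ 2-allyl-6-methoxy ketone 11 ⇐ enone 6, by reductive allylation and α'-hydroxylation/methylation.
4. 6 ⇐ (−)-quinic acid 1, which supplies C2 and C3 of the target; these two centres steer C1, C5, C6 and C7.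
5. Ring order: the six-membered carbocycle is bought; the five-membered ketone ring, and with it the bicyclo[3.2.1]octane, is formed in the key step.

Locants: 4–13 use cyclohexanone numbering (C1 carbonyl, C2 allyl carbon, C4/C5 dioxolane carbons, C6 methoxy carbon). 15–18 use bicyclo[3.2.1]octane numbering (C1 OMe bridgehead, C2 OH, C3 OMe, C5 allyl bridgehead, C6 methyl, C7 aryl, C8 carbonyl). Cyclohexanone C2, C6, C5, C4 become bicyclic C5, C1, C2, C3.

Assumption: (E)-isoelemicin 14 is bought as such.

## Route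

Step 1
Reactants: 1 (−)-quinic acid
Product: 2 3,4-O-isopropylidene-1,5-quinic lactone
Conditions: Me2C(OMe)2, TsOH·H2O (cat.), acetone, reflux
Reagents that add atoms: 2,2-dimethoxypropane, COC(C)(C)OC
Why: Acid-catalysed acetonide formation on the only cis-vicinal diol (C3/C4) with lactonisation of the C1 acid onto the cis C5 hydroxyl; all stereocentres of quinic acid are untouched.

Step 2
Reactants: 2 3,4-O-isopropylidene-1,5-quinic lactone
Product: 3 1-(hydroxymethyl)-3,4-O-isopropylidenecyclohexane-1,3,4,5-tetrol (quinic acid configuration)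
Conditions: NaBH4, EtOH, 0 °C → rt
Reagents that add atoms: none
Why: NaBH4 reduction of the α-hydroxy-activated lactone to the diol; no stereocentre is affected.

Step 3
Reactants: 3 1-(hydroxymethyl)-3,4-O-isopropylidenecyclohexane-1,3,4,5-tetrol
Product: 4 (3R,4S,5R)-3-hydroxy-4,5-(isopropylidenedioxy)cyclohexan-1-one
Conditions: NaIO4, H2O (pH 6 phosphate buffer), 0 °C → rt
Reagents that add atoms: none
Why: Malaprade periodate cleavage of the only free 1,2-diol (tertiary OH/CH2OH) excises the exocyclic carbon and leaves the ketone; the 1,3-related secondary OH and the acetonide are inert.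

Step 4
Reactants: 4 (3R,4S,5R)-3-hydroxy-4,5-(isopropylidenedioxy)cyclohexan-1-one
Product: 6 (4S,5R)-4,5-(isopropylidenedioxy)cyclohex-2-en-1-one, via 3-O-mesylate 5 (not isolated)
Conditions: MsCl, Et3N, CH2Cl2, 0 °C → rt
Reagents that add atoms: none
Why: Mesylation of the β-hydroxyl followed by E1cB elimination in the same flask gives the enone; the two dioxolane stereocentres (future C2 and C3 of the target) are not touched.

Step 5
Reactants: 6 (4S,5R)-4,5-(isopropylidenedioxy)cyclohex-2-en-1-one
Product: 8 (4S,5R)-2-allyl-4,5-(isopropylidenedioxy)cyclohexan-1-one (C2 epimers), via lithium (4S,5R)-4,5-(isopropylidenedioxy)cyclohex-1-en-1-olate 7 (not isolated)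
Conditions: LiBH(s-Bu)3, THF, −78 °C; then allyl bromide, DMPU, −78 → 0 °C
Reagents that add atoms: allyl bromide, C=CCBr
Why: Reductive alkylation of an enone: LiBH(s-Bu)3 adds 1,4 to the β-unsubstituted cyclohexenone to give one regio-defined enolate, which is C-allylated; the new C2 centre is irrelevant because it becomes sp2 again in step 8.

Step 6
Reactants: 8 (4S,5R)-2-allyl-4,5-(isopropylidenedioxy)cyclohexan-1-one
Product: 10 (4S,5R)-2-allyl-6-hydroxy-4,5-(isopropylidenedioxy)cyclohexan-1-one, via lithium 3-allyl-5,6-(isopropylidenedioxy)cyclohex-1-en-2-olate 9 (not isolated)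
Conditions: LiN(i-Pr)2, THF, −78 °C; then (±)-2-(phenylsulfonyl)-3-phenyloxaziridine, −78 °C; aq. NH4Cl
Reagents that add atoms: 2-(phenylsulfonyl)-3-phenyloxaziridine, O=S(=O)(c1ccccc1)N1OC1c1ccccc1
Why: Kinetic deprotonation at the CH2 rather than the allyl-bearing CH, then electrophilic enolate hydroxylation (Davis oxidation) anti to the neighbouring dioxolane oxygen; −78 °C keeps the β-alkoxy enolate 9 from eliminating, and the C6 configuration is erased in step 9.

Step 7
Reactants: 10 (4S,5R)-2-allyl-6-hydroxy-4,5-(isopropylidenedioxy)cyclohexan-1-one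
Product: 11 (4S,5S)-2-allyl-6-methoxy-4,5-(isopropylidenedioxy)cyclohexan-1-one
Conditions: MeI, Ag2O, 4 Å MS, MeCN, 40 °C, dark
Reagents that add atoms: iodomethane, CI
Why: Purdie methylation etherifies the α-ketol under neutral conditions, avoiding base-induced α-ketol shift or β-elimination; alkene, ketone and acetonide are inert.

Step 8
Reactants: 11 (4S,5S)-2-allyl-6-methoxy-4,5-(isopropylidenedioxy)cyclohexan-1-one
Product: 13 (4S,5S)-2-allyl-1-(tert-butyldimethylsilyloxy)-6-methoxy-4,5-(isopropylidenedioxy)cyclohex-1-ene, via lithium 2-allyl-6-methoxy-4,5-(isopropylidenedioxy)cyclohex-1-en-1-olate 12 (not isolated)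
Conditions: LiN(i-Pr)2, THF, −78 °C; then t-BuMe2SiCl, DMPU, −78 → 0 °C
Reagents that add atoms: tert-butyldimethylsilyl chloride, CC(C)(C)[Si](C)(C)Cl
Why: Kinetic enolisation of an α-alkoxy ketone by LiN(i-Pr)2 is expected to go away from the alkoxy-bearing carbon (lone-pair repulsion disfavours the α-methoxy carbanion, as in lactate-derived ketones), and O-silylation of the tetrasubstituted enolate fixes C2 as the enol-ether β-carbon for step 9.

Step 9
Reactants: 13 (4S,5S)-2-allyl-1-(tert-butyldimethylsilyloxy)-6-methoxy-4,5-(isopropylidenedioxy)cyclohex-1-ene; 14 (E)-isoelemicin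
Product: 16 (1S,2S,3S,5R,6R,7S)-5-allyl-2,3-(isopropylidenedioxy)-1-methoxy-6-methyl-7-(3,4,5-trimethoxyphenyl)bicyclo[3.2.1]octan-8-one, via O-silyloxocarbenium ion 15 (not isolated)
Conditions: 14 (3 equiv), carbon-felt anode, Pt cathode, undivided cell, constant current (2.2 F/mol), LiClO4 (1 M), MeNO2/CH2Cl2, 2,6-di-tert-butylpyridine (2.5 equiv), 0 °C; aq. NaHCO3
Reagents that add atoms: none
Why: Proposed new method: anodic dehydrogenative (3+2) annulation of an enol silane with an aryl alkene — one-electron oxidation of either partner (both estimated near 1.1–1.2 V vs SCE) gives the same first bond, C2 of 13 to the methyl-bearing alkene carbon, because the β-carbon of an enol-ether radical cation is electrophilic and that of the neutral enol ether nucleophilic (anodic olefin-coupling polarity); the resulting O-silyl oxocarbenium has a single α-hydrogen (H-6, acidified by the methoxy group), which the hindered pyridine removes to give a 1-siloxy-2-methoxyalkene, the trimethoxybenzyl radical is oxidised to the cation at much lower potential, and 5-exo C–C closure (C6 of 13 to the benzylic carbon) gives 15, which loses silicon on work-up — the stepwise equivalent of a 1-methoxy-2-siloxyallyl cation (3+2); stereocontrol: the alkene adds to the ring face opposite the cis-fused dioxolane (bought centres C4/C5 of 13), the only face from which the bridged cyclopentanone can close with the dioxolane exo, the E geometry is kept (trans aryl/methyl) and the aryl group takes the exo position beside the carbonyl bridge with the smaller methyl endo, which sets C1, C5, C6 and C7 of 16; closest known reaction types: Yamamura-type anodic phenol–propenylarene cycloaddition, anodic enol ether–olefin coupling, and the thermal (3+2) of 2-siloxyallyl cations with styrenes (Noyori-type cyclopentanone annulation).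

Step 10
Reactants: 16 (1S,2S,3S,5R,6R,7S)-5-allyl-2,3-(isopropylidenedioxy)-1-methoxy-6-methyl-7-(3,4,5-trimethoxyphenyl)bicyclo[3.2.1]octan-8-one
Product: 17 (1S,2S,3S,5R,6R,7S)-5-allyl-2,3-dihydroxy-1-methoxy-6-methyl-7-(3,4,5-trimethoxyphenyl)bicyclo[3.2.1]octan-8-one
Conditions: AcOH/H2O (4:1), 40 °C
Reagents that add atoms: none
Why: Acid hydrolysis of the isopropylidene ketal; the ketone sits between two fully substituted bridgeheads and cannot enolise, so no centre can epimerise, and the allyl group and aryl ethers are inert.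

Step 11
Reactants: 17 (1S,2S,3S,5R,6R,7S)-5-allyl-2,3-dihydroxy-1-methoxy-6-methyl-7-(3,4,5-trimethoxyphenyl)bicyclo[3.2.1]octan-8-one
Product: 18 (1S,2S,3S,5R,6R,7S)-5-allyl-2-hydroxy-1,3-dimethoxy-6-methyl-7-(3,4,5-trimethoxyphenyl)bicyclo[3.2.1]octan-8-one (CNP0275320.2)
Conditions: Me3OBF4 (1.2 equiv), 2,6-di-tert-butyl-4-methylpyridine, CH2Cl2, 0 °C → rt
Reagents that add atoms: trimethyloxonium tetrafluoroborate, C[O+](C)C.F[B-](F)(F)F
Why: Meerwein-salt O-methylation with a hindered base: the equatorial C3 hydroxyl next to the C4 methylene should be alkylated ahead of the axial C2 hydroxyl flanked by the quaternary C1, and the non-basic conditions avoid retro-aldol opening of the β-hydroxy ketone.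

## Compound list

1 | (−)-quinic acid, (1S,3R,4S,5R)-1,3,4,5-tetrahydroxycyclohexane-1-carboxylic acid | OC(=O)[C@]1(O)C[C@@H](O)[C@@H](O)[C@H](O)C1 | starting material
2 | 3,4-O-isopropylidene-1,5-quinic lactone (configuration of 1 retained) | O=C1[C@]2(O)C[C@@H]3[C@@H](OC(C)(C)O3)[C@H](O1)C2 | intermediate
3 | 1-(hydroxymethyl)-3,4-O-isopropylidenecyclohexane-1,3,4,5-tetrol (quinic acid configuration) | OC[C@]1(O)C[C@@H]2[C@@H](OC(C)(C)O2)[C@H](O)C1 | intermediate
4 | (3R,4S,5R)-3-hydroxy-4,5-(isopropylidenedioxy)cyclohexan-1-one | O=C1C[C@@H]2[C@@H](OC(C)(C)O2)[C@H](O)C1 | intermediate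
5 | 3-O-methanesulfonate of 4, configuration unchanged (not isolated) | O=C1C[C@@H]2[C@@H](OC(C)(C)O2)[C@H](OS(C)(=O)=O)C1 | intermediate
6 | (4S,5R)-4,5-(isopropylidenedioxy)cyclohex-2-en-1-one | O=C1C=C[C@@H]2OC(C)(C)O[C@@H]2C1 | intermediate
7 | lithium (4S,5R)-4,5-(isopropylidenedioxy)cyclohex-1-en-1-olate (not isolated) | [Li+].[O-]C1=CC[C@@H]2OC(C)(C)O[C@@H]2C1 | intermediate
8 | (4S,5R)-2-allyl-4,5-(isopropylidenedioxy)cyclohexan-1-one, mixture of C2 epimers | C=CCC1C[C@@H]2OC(C)(C)O[C@@H]2CC1=O | intermediate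
9 | lithium enolate of 8 toward C6, lithium 3-allyl-5,6-(isopropylidenedioxy)cyclohex-1-en-2-olate (not isolated) | [Li+].C=CCC1C[C@@H]2OC(C)(C)O[C@@H]2C=C1[O-] | intermediate
10 | (4S,5R)-2-allyl-6-hydroxy-4,5-(isopropylidenedioxy)cyclohexan-1-one, C2 epimers, 6-OH expected trans to the dioxolane | C=CCC1C[C@@H]2OC(C)(C)O[C@@H]2C(O)C1=O | intermediate
11 | (4S,5S)-2-allyl-6-methoxy-4,5-(isopropylidenedioxy)cyclohexan-1-one, C2 epimers | C=CCC1C[C@@H]2OC(C)(C)O[C@@H]2C(OC)C1=O | intermediate
12 | lithium 2-allyl-6-methoxy-4,5-(isopropylidenedioxy)cyclohex-1-en-1-olate (not isolated) | [Li+].C=CCC1=C([O-])C(OC)[C@H]2OC(C)(C)O[C@H]2C1 | intermediate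
13 | (4S,5S)-2-allyl-1-(tert-butyldimethylsilyloxy)-6-methoxy-4,5-(isopropylidenedioxy)cyclohex-1-ene | C=CCC1=C(O[Si](C)(C)C(C)(C)C)C(OC)[C@H]2OC(C)(C)O[C@H]2C1 | intermediate
14 | (E)-isoelemicin, (E)-1,2,3-trimethoxy-5-(prop-1-en-1-yl)benzene | C/C=C/c1cc(OC)c(OC)c(OC)c1 | starting material
15 | O-(tert-butyldimethylsilyl) oxocarbenium ion of 16 (not isolated) | C=CC[C@]12C[C@@H]3OC(C)(C)O[C@@H]3[C@](OC)(C1=[O+][Si](C)(C)C(C)(C)C)[C@H](c1cc(OC)c(OC)c(OC)c1)[C@H]2C | intermediate
16 | (1S,2S,3S,5R,6R,7S)-5-allyl-2,3-(isopropylidenedioxy)-1-methoxy-6-methyl-7-(3,4,5-trimethoxyphenyl)bicyclo[3.2.1]octan-8-one | C=CC[C@]12C[C@@H]3OC(C)(C)O[C@@H]3[C@](OC)(C1=O)[C@H](c1cc(OC)c(OC)c(OC)c1)[C@H]2C | intermediate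
17 | (1S,2S,3S,5R,6R,7S)-5-allyl-2,3-dihydroxy-1-methoxy-6-methyl-7-(3,4,5-trimethoxyphenyl)bicyclo[3.2.1]octan-8-one | C=CC[C@]12C[C@H](O)[C@H](O)[C@](OC)(C1=O)[C@H](c1cc(OC)c(OC)c(OC)c1)[C@H]2C | intermediate
18 | (1S,2S,3S,5R,6R,7S)-5-allyl-2-hydroxy-1,3-dimethoxy-6-methyl-7-(3,4,5-trimethoxyphenyl)bicyclo[3.2.1]octan-8-one | C=CC[C@]12C[C@H](OC)[C@H](O)[C@](OC)(C1=O)[C@H](c1cc(OC)c(OC)c(OC)c1)[C@H]2C | target

## Step count and risks

Total steps: 11. Longest linear sequence: 11 steps (1 → 18); 14 is bought.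

The three steps most likely to fail:

**Step 9 (proposed new anodic annulation).** Likely failure modes are alkene radical-cation dimerisation, cyclobutane formation, or anodic desaturation of the enol silane. The fallback uses known chemistry and sets out from 13. N-Chlorosuccinimide (THF, −78 °C) chlorinates the enol ether at C2 to give (4S,5S)-2-allyl-2-chloro-6-methoxy-4,5-(isopropylidenedioxy)cyclohexan-1-one F1. F1 and 14 with Et3N in CF3CH2OH (Föhlisch conditions) generate the methoxy-substituted oxyallyl cation thermally, by enolisation toward C6 and loss of chloride. Its (3+2) capture by the aryl alkene (Noyori-type oxyallyl–styrene annulation), again anti to the dioxolane, comes back to the route at 16.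

**Step 8 (regioselective enolisation).** Deprotonation at the methoxy-bearing C6 would give the wrong enol ether or β-elimination of the dioxolane oxygen. The fallback sets out from 8 and makes the regiochemistry structural. LiN(i-Pr)2 then PhSSO2Ph sulfenylates the kinetic CH2 enolate to give the 6-(phenylthio) ketone F2. N-Chlorosuccinimide (CH2Cl2, 0 °C) gives the α-chloro sulfide F3, and methanolysis (MeOH, 2,6-lutidine) gives the O,S-ketal F4. C6 is now quaternary, so TBSOTf/Et3N can enolise only toward C2 and gives the silyl enol ether F5 as a single regioisomer. F5 is electrolysed with 14 under the conditions of step 9, the phenylthio group leaving from the radical cation in place of H-6 (anodic C–S cleavage as in thioglycoside activation). This comes back to the route at 16.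

**Step 5 (reductive allylation).** Competing 1,2-reduction or sluggish or multiple alkylation of the borane-complexed enolate is possible. The fallback sets out from 6. I2/pyridine (CH2Cl2) gives the 2-iodoenone F6. Stille coupling with allyltributylstannane (Pd(PPh3)4, zerovalent palladium, with CuI in DMF) gives the 2-allylenone F7. Chemoselective 1,4-reduction with [(Ph3P)CuH]6 in wet benzene leaves the terminal alkene alone and comes back to the route at 8.

## Further compounds

F1 | step 9 | (4S,5S)-2-allyl-2-chloro-6-methoxy-4,5-(isopropylidenedioxy)cyclohexan-1-one | C=CCC1(Cl)C[C@@H]2OC(C)(C)O[C@@H]2C(OC)C1=O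
F2 | step 8 | (4S,5S)-2-allyl-6-(phenylthio)-4,5-(isopropylidenedioxy)cyclohexan-1-one | C=CCC1C[C@@H]2OC(C)(C)O[C@@H]2C(Sc3ccccc3)C1=O
F3 | step 8 | (4S,5S)-2-allyl-6-chloro-6-(phenylthio)-4,5-(isopropylidenedioxy)cyclohexan-1-one | C=CCC1C[C@@H]2OC(C)(C)O[C@@H]2C(Cl)(Sc3ccccc3)C1=O
F4 | step 8 | (4S,5S)-2-allyl-6-methoxy-6-(phenylthio)-4,5-(isopropylidenedioxy)cyclohexan-1-one | C=CCC1C[C@@H]2OC(C)(C)O[C@@H]2C(OC)(Sc3ccccc3)C1=O
F5 | step 8 | (4S,5S)-2-allyl-1-(tert-butyldimethylsilyloxy)-6-methoxy-6-(phenylthio)-4,5-(isopropylidenedioxy)cyclohex-1-ene | C=CCC1=C(O[Si](C)(C)C(C)(C)C)C(OC)(Sc3ccccc3)[C@H]2OC(C)(C)O[C@H]2C1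
F6 | step 5 | (4S,5R)-2-iodo-4,5-(isopropylidenedioxy)cyclohex-2-en-1-one | O=C1C(I)=C[C@@H]2OC(C)(C)O[C@@H]2C1
F7 | step 5 | (4S,5R)-2-allyl-4,5-(isopropylidenedioxy)cyclohex-2-en-1-one | C=CCC1=C[C@@H]2OC(C)(C)O[C@@H]2CC1=O
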